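The easy step comes first: under a steady feed, the share of the charge that has gone in is the time over the dosing time, and whatever has gone in but is not in chains is free monomer. So each reading also gives [free monomer].

| setting | Saturday's | Tuesday's | Thursday's | oak | ash |
|---|---|---|---|---|---|
| free monomer | 0.11 M (fed, over 6.0 h) | 0.11 M (fed, over 6.0 h) | 0.055 M (fed, over 6.0 h) | 0.11 M (fed, over 6.0 h) | 0.11 M (fed, over 25 h) |
| transfer agent | 3.3 mM | 3.3 mM | 3.3 mM | 3.30 mM | 3.30 mM |
| initiator | 3.7 mM | 8.2 mM | 5.5 mM | 5.5 mM | 5.5 mM |
| remark | run made earlier | run made earlier | run made earlier |  |  |
| time |  |  |  | 8.0 h | 8.0 h |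

| Saturday's: time / h | Saturday's: monomer in chains / % | Tuesday's: time / h | Tuesday's: monomer in chains / % | Thursday's: time / h | Thursday's: monomer in chains / % |
|---|---|---|---|---|---|
| 0.500 | 0.3 | 0.500 | 1.6 | 1.50 | 7.9 |
| 1.33 | 3.7 | 1.33 | 10.1 | 3.00 | 17.1 |
| 3.00 | 10.4 | 3.00 | 22.5 | 5.00 | 33.5 |
| 6.00 | 29.9 | 6.00 | 52.8 | 6.00 | 43.3 |

(scatter of a reading: 1 percentage point)

- the average divides the monomer in chains by the number of chains begun, living and dead together
- the earlier runs were read with a standard deviation of 1 percentage point
- percentages count the whole charge, also what has not yet gone in
- the earlier runs do not show the number of chains; that part of a forecast is a guess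

- which of the two ends with the longer chains by the average number of monomer units in a chain (chains begun, living or dead) ("neither" if they lie within 10%) (oak / ash / neither)
- average number of monomer units in a chain (chains begun, living or dead) at the end, oak
- average number of monomer units in a chain (chains begun, living or dead) at the end, ash

We carry one quantity, the mean uptake constant k̄: percent going into chains per hour, divided by the mean percent of free monomer standing (a pseudo-first-order constant). We read it from Thursday's run, which has the initiator of oak and ash.

Thursday's run, from the start to 1.50 h: 0.616 /h
Then to 3.00 h: 0.245 /h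
Then to 6.00 h: k̄ = 0.195 /h

The reading falls by a factor 2.51 and then by 1.26, so the late constant is a third of the opening one. Tuesday's run, at the full charge and scaled to oak's initiator, gives 0.181 /h, so we treat k̄ as free of the monomer charge.

With k̄ held constant, [free monomer] climbs toward the feed rate over k̄, reaching that ceiling times one minus e to the minus k̄t, and decays at k̄ after the feed. Our own reckoning gives:

oak: free at end of feed 59.0%, free at 8.0 h 39.9%, in chains 60.1%
ash: free at 8.0 h 16.2%, in chains 15.8%

Using the higher constant 0.245 /h instead moves ash to 18.0%, which is the error of taking the mean. The chain count is a guess; we take one chain per initiator charged, which gives 12.0 for oak and 3.16 for ash.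

The forecast also names oak, with 11 for oak and 3.5 for ash; its numbers differ from ours mainly through its guess at the chain count, “about 6 mM for oak and somewhat fewer for ash”, where we took one chain per initiator charged in both flasks.

The flask gives oak, with 12.0 and 3.47.

    free monomer + initiator → living end + monomer in chains (k = 0.0503 /M/s)
    living end + transfer agent → dead chain (kL = 0.0159 /M/s)
    initiator → spent initiator (k = 1.74 × 10⁻⁵ /s)
    free monomer + living end → monomer in chains + living end, rate k4*[living end]*[free monomer] (k = 0.0151 /M/s)

For ash, k̄ gave 15.8% in chains, and the flask holds 15.6%. The gap between the flasks comes from the difference in dosing time: ash given oak's feed ends at 12.0 instead of 3.47. The neighbour of ash with 0.19 M of free monomer holds 15.1% in chains, and the same k̄ percent with one chain per initiator gives 5.46 against its simulated 5.64.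

(The runs were computed with made-up constants; noise was put on by code.)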